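**Plan**

- Retrosynthesis: the C6'=C7' bond is cut first (cross-metathesis), then both C–O bonds of the C2'–C3' oxirane (oxygen-atom transfer to an E alkene), then O8–CH3 and O7–C1', then C1'–C2' and C3'–CH3 (methylalumination with formaldehyde capture), and last C4'–C5' (propargylation of acrolein).
- Forward: the seven-carbon side chain is built linearly (steps 1–5), joined to O7 of daphnetin, and O8 is methylated. The oxirane is the only ring made (step 8), since both coumarin rings come from daphnetin, and the isobutenyl terminus is added last.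
- Enabling feature: in 13 the E-trisubstituted C2'=C3' bond is the only electron-rich alkene. C6'=C7' is still a monosubstituted vinyl group next to the silyloxy carbon C5', and the C3=C4 bond of the pyranone ring is conjugated with the lactone carbonyl.
- Stereochemistry: C5' (R) comes from a lipase kinetic resolution. The E geometry of C2'=C3' comes from syn methylalumination. C2' and C3' (R,R) come from the D-fructose-derived Shi ketone, and their trans relationship follows from the E alkene.

Key step: step 8

Remark: the side chain is numbered C1' (OCH2) to C7'; the lipase is assumed to treat vinyl as the smaller and propargyl as the larger carbinol substituent, so that the unreacted alcohol is (R).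

**Route**

Step 1
Reactants: 1 acrolein; 2 propargyl bromide
Product: 4 rac-hex-1-en-5-yn-3-ol, via allenylzinc bromide 3 (not isolated)
Conditions: Zn dust, THF, 0 °C → rt; sat. aq. NH4Cl
Reagents that add atoms: none
Why: Barbier-type propargylation, in which zinc inserts into the C–Br bond and the allenylzinc bromide adds 1,2 to the aldehyde through a cyclic SE2' transition state, which should give the homopropargylic carbinol (racemic at C5') and not the allenyl isomer or the conjugate adduct.

Step 2
Reactants: 4 rac-hex-1-en-5-yn-3-ol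
Product: 5 (3R)-hex-1-en-5-yn-3-ol
Conditions: Novozym 435 (immobilised Candida antarctica lipase B), vinyl acetate, hexane, rt, stopped shortly after half conversion; chromatography
Reagents that add atoms: none
Why: Lipase-catalysed kinetic resolution by irreversible acyl transfer from vinyl acetate, in which the (S)-alcohol should be acetylated faster (vinyl small, propargyl large), so that running past half conversion should leave the (R)-alcohol and thereby fix C5' of the target.

Step 3
Reactants: 5 (3R)-hex-1-en-5-yn-3-ol
Product: 6 tert-butyl{[(3R)-hex-1-en-5-yn-3-yl]oxy}dimethylsilane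
Conditions: TBSCl, imidazole, DMF, 0 °C → rt
Reagents that add atoms: tert-butyldimethylsilyl chloride, CC(C)(C)[Si](C)(C)Cl
Why: Silylation of the secondary alcohol with the imidazole-activated silyl chloride, which masks the hydroxyl for the organoaluminium, bromination, alkylation and dioxirane steps and leaves alkyne, alkene and stereocentre untouched.

Step 4
Reactants: 6 tert-butyl{[(3R)-hex-1-en-5-yn-3-yl]oxy}dimethylsilane
Product: 9 (2E,5R)-5-{[tert-butyl(dimethyl)silyl]oxy}-3-methylhepta-2,6-dien-1-ol, via alkenyldimethylalane 7 (not isolated), via lithium alkenylalanate 8 (not isolated)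
Conditions: Me3Al (2.5 equiv), Cp2ZrCl2 (0.25 equiv), CH2Cl2, 0 °C → rt; volatiles removed; n-BuLi, THF–hexane, −78 °C; (CH2O)n, −78 °C → rt; aq. KNaC4H4O6 (potassium sodium tartrate)
Reagents that add atoms: trimethylaluminium, C[Al](C)C; paraformaldehyde (as formaldehyde), C=O
Why: Negishi zirconium-catalysed methylalumination adds CH3 and Al syn across the terminal alkyne with CH3 on the internal carbon, and the alanate formed with n-BuLi attacks formaldehyde with retention at the alkenyl carbon, which fixes the E geometry of C2'=C3' while the monosubstituted alkene and the silyl ether should be left alone.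

Step 5
Reactants: 9 (2E,5R)-5-{[tert-butyl(dimethyl)silyl]oxy}-3-methylhepta-2,6-dien-1-ol
Product: 10 {[(3R,5E)-7-bromo-5-methylhepta-1,5-dien-3-yl]oxy}(tert-butyl)dimethylsilane
Conditions: CBr4, PPh3, CH2Cl2, 0 °C; used without storage
Reagents that add atoms: tetrabromomethane, BrC(Br)(Br)Br
Why: Appel bromination, in which the alcohol attacks the bromophosphonium ion and bromide displaces triphenylphosphine oxide from the primary allylic carbon by SN2 under near-neutral conditions, which should keep the E alkene and the silyl ether.

Step 6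
Reactants: 10 {[(3R,5E)-7-bromo-5-methylhepta-1,5-dien-3-yl]oxy}(tert-butyl)dimethylsilane; 11 daphnetin (7,8-dihydroxy-2H-chromen-2-one)
Product: 12 7-{[(2E,5R)-5-{[tert-butyl(dimethyl)silyl]oxy}-3-methylhepta-2,6-dien-1-yl]oxy}-8-hydroxy-2H-chromen-2-one
Conditions: 11 (1.5 equiv), KHCO3 (1.1 equiv), DMF, 40 °C
Reagents that add atoms: none
Why: Williamson etherification made regioselective by acidity, since the 7-OH is the more acidic phenol (its anion is conjugated through C4a and C3=C4 with the lactone carbonyl), so a hydrogen carbonate base with the bromide as limiting reagent should give SN2 alkylation at O7 only.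

Step 7
Reactants: 12 7-{[(2E,5R)-5-{[tert-butyl(dimethyl)silyl]oxy}-3-methylhepta-2,6-dien-1-yl]oxy}-8-hydroxy-2H-chromen-2-one
Product: 13 7-{[(2E,5R)-5-{[tert-butyl(dimethyl)silyl]oxy}-3-methylhepta-2,6-dien-1-yl]oxy}-8-methoxy-2H-chromen-2-one
Conditions: MeI, K2CO3, acetone, 50 °C
Reagents that add atoms: iodomethane, CI
Why: Williamson methylation of the remaining, less acidic 8-phenol with the stronger carbonate base, under which the silyl ether, the lactone and both alkenes should be inert.

Step 8
Reactants: 13 7-{[(2E,5R)-5-{[tert-butyl(dimethyl)silyl]oxy}-3-methylhepta-2,6-dien-1-yl]oxy}-8-methoxy-2H-chromen-2-one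
Product: 14 7-{[(2R,3R)-3-[(2R)-2-{[tert-butyl(dimethyl)silyl]oxy}but-3-en-1-yl]-3-methyloxiran-2-yl]methoxy}-8-methoxy-2H-chromen-2-one
Conditions: D-fructose-derived Shi ketone (0.3–1.0 equiv), Oxone (2KHSO5·KHSO4·K2SO4), K2CO3, Bu4NHSO4 (cat.), MeCN–CH2(OMe)2 / aq. Na2B4O7–Na2EDTA buffer, pH 10.5, 0 °C
Reagents that add atoms: potassium peroxymonosulfate (active part of Oxone), [K+].[O-]S(=O)(=O)OO
Why: KHSO5 adds to the carbonyl of the Shi ketone and the adduct closes to a chiral dioxirane, which transfers one oxygen atom to the C2'=C3' alkene through a concerted spiro transition state; this is the Shi asymmetric epoxidation of trans-disubstituted and trisubstituted alkenes. The oxirane ring is closed by this single [2+1] oxygen-atom transfer, in which both C–O bonds form on the same alkene face, so the E geometry from step 4 becomes the trans relationship of C1' and C4'. The configuration at C2' and C3' is set by the catalyst: the D-fructose-derived ketone is the enantiomer that gives (R,R)-epoxides from E alkenes of this substitution pattern, and the remote C5' centre should have little influence. The step needs site selectivity, and the substrate secures it, because the electrophilic dioxirane should prefer the trisubstituted alkene over the monosubstituted vinyl group (further deactivated by the allylic silyloxy group) and over the electron-poor coumarin C3=C4 bond. The silyl ether at C5' excludes oxidation of the allylic carbinol and hydroxyl-assisted opening of the new oxirane, and pH 10.5 at 0 °C limits Baeyer–Villiger decay of the catalyst while the lactone should survive the short exposure. Because the allylic aryloxy group slows the alkene, a high catalyst loading is planned.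

Step 9
Reactants: 14 7-{[(2R,3R)-3-[(2R)-2-{[tert-butyl(dimethyl)silyl]oxy}but-3-en-1-yl]-3-methyloxiran-2-yl]methoxy}-8-methoxy-2H-chromen-2-one
Product: 15 7-{[(2R,3R)-3-[(2R)-2-hydroxybut-3-en-1-yl]-3-methyloxiran-2-yl]methoxy}-8-methoxy-2H-chromen-2-one
Conditions: Bu4NF, AcOH (1:1), THF, 0 °C → rt
Reagents that add atoms: none
Why: Fluoride-induced desilylation driven by the strong Si–F bond, buffered with acetic acid so that the alkoxide is protonated at once and the lactone, the oxirane and all three stereocentres should be unaffected.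

Step 10
Reactants: 15 7-{[(2R,3R)-3-[(2R)-2-hydroxybut-3-en-1-yl]-3-methyloxiran-2-yl]methoxy}-8-methoxy-2H-chromen-2-one; 16 2-methylbut-2-ene
Product: 17 7-{[(2R,3R)-3-[(2R)-2-hydroxy-4-methylpent-3-en-1-yl]-3-methyloxiran-2-yl]methoxy}-8-methoxy-2H-chromen-2-one (CNP0223665.1)
Conditions: second-generation Grubbs catalyst (H2IMes)(PCy3)Cl2Ru=CHPh (5 mol%), 16 (large excess), CH2Cl2, 40 °C, sealed vessel
Reagents that add atoms: none
Why: Olefin cross-metathesis, in which the ruthenium alkylidene exchanges the terminal CH2 of the vinyl carbinol for the isopropylidene unit of 2-methylbut-2-ene with loss of propene, while the trisubstituted product alkene, the conjugated coumarin C3=C4 bond and the oxirane should not react and no stereocentre or alkene geometry is at stake.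

**Compound list**

1 | acrolein (prop-2-enal) | C=CC=O | starting material
2 | propargyl bromide (3-bromoprop-1-yne) | C#CCBr | starting material
3 | allenylzinc bromide (not isolated) | C=C=C[Zn]Br | intermediate
4 | rac-hex-1-en-5-yn-3-ol | C=CC(O)CC#C | intermediate
5 | (3R)-hex-1-en-5-yn-3-ol | C#CC[C@@H](O)C=C | intermediate
6 | tert-butyl{[(3R)-hex-1-en-5-yn-3-yl]oxy}dimethylsilane | C#CC[C@@H](O[Si](C)(C)C(C)(C)C)C=C | intermediate
7 | [(1E,4R)-4-{[tert-butyl(dimethyl)silyl]oxy}-2-methylhexa-1,5-dien-1-yl]dimethylalane (not isolated) | C[Al](C)/C=C(\C)C[C@@H](O[Si](C)(C)C(C)(C)C)C=C | intermediate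
8 | lithium butyl[(1E,4R)-4-{[tert-butyl(dimethyl)silyl]oxy}-2-methylhexa-1,5-dien-1-yl]dimethylalanate (not isolated) | [Li+].CCCC[Al-](C)(C)/C=C(\C)C[C@@H](O[Si](C)(C)C(C)(C)C)C=C | intermediate
9 | (2E,5R)-5-{[tert-butyl(dimethyl)silyl]oxy}-3-methylhepta-2,6-dien-1-ol | OC/C=C(\C)C[C@@H](O[Si](C)(C)C(C)(C)C)C=C | intermediate
10 | {[(3R,5E)-7-bromo-5-methylhepta-1,5-dien-3-yl]oxy}(tert-butyl)dimethylsilane | BrC/C=C(\C)C[C@@H](O[Si](C)(C)C(C)(C)C)C=C | intermediate
11 | daphnetin (7,8-dihydroxy-2H-chromen-2-one) | Oc1ccc2ccc(=O)oc2c1O | starting material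
12 | 7-{[(2E,5R)-5-{[tert-butyl(dimethyl)silyl]oxy}-3-methylhepta-2,6-dien-1-yl]oxy}-8-hydroxy-2H-chromen-2-one | Oc1c(OC/C=C(\C)C[C@@H](O[Si](C)(C)C(C)(C)C)C=C)ccc2ccc(=O)oc12 | intermediate
13 | 7-{[(2E,5R)-5-{[tert-butyl(dimethyl)silyl]oxy}-3-methylhepta-2,6-dien-1-yl]oxy}-8-methoxy-2H-chromen-2-one | COc1c(OC/C=C(\C)C[C@@H](O[Si](C)(C)C(C)(C)C)C=C)ccc2ccc(=O)oc12 | intermediate
14 | 7-{[(2R,3R)-3-[(2R)-2-{[tert-butyl(dimethyl)silyl]oxy}but-3-en-1-yl]-3-methyloxiran-2-yl]methoxy}-8-methoxy-2H-chromen-2-one | COc1c(OC[C@H]2O[C@]2(C)C[C@@H](O[Si](C)(C)C(C)(C)C)C=C)ccc2ccc(=O)oc12 | intermediate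
15 | 7-{[(2R,3R)-3-[(2R)-2-hydroxybut-3-en-1-yl]-3-methyloxiran-2-yl]methoxy}-8-methoxy-2H-chromen-2-one | COc1c(OC[C@H]2O[C@]2(C)C[C@@H](O)C=C)ccc2ccc(=O)oc12 | intermediate
16 | 2-methylbut-2-ene | CC=C(C)C | starting material
17 | 7-{[(2R,3R)-3-[(2R)-2-hydroxy-4-methylpent-3-en-1-yl]-3-methyloxiran-2-yl]methoxy}-8-methoxy-2H-chromen-2-one (CNP0223665.1) | COc1c(OC[C@H]2O[C@]2(C)C[C@@H](O)C=C(C)C)ccc2ccc(=O)oc12 | target

**Step count**

Total: 10 steps. Longest linear sequence: 10 steps (acrolein and propargyl bromide to 17; daphnetin enters at step 6 and 2-methylbut-2-ene at step 10).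

**Steps most likely to fail, with fallbacks**

Step 8. Oxygen transfer to the C2'=C3' alkene may be slow or poorly face-selective because the allylic aryloxy group withdraws electron density, so that catalyst decay or lactone hydrolysis at pH 10.5 could overtake epoxidation. The fallback sets out from allylic alcohol 9 and places the oxirane under hydroxyl direction before the aryl ether is made. Sharpless asymmetric epoxidation of 9 (Ti(OiPr)4, D-(−)-diethyl tartrate, t-BuOOH, 4 Å molecular sieves, CH2Cl2, −20 °C) should give [(2R,3R)-3-{(2R)-2-[(tert-butyldimethylsilyl)oxy]but-3-en-1-yl}-3-methyloxiran-2-yl]methanol F1, the enantiomeric series to that obtained from E allylic alcohols with the L-(+)-tartrate. Tosylation (TsCl, Et3N, DMAP, CH2Cl2, 0 °C) should give the epoxy tosylate F2. Alkylation of daphnetin 11 with F2 (KHCO3, DMF) should give 7-{[(2R,3R)-3-{(2R)-2-[(tert-butyldimethylsilyl)oxy]but-3-en-1-yl}-3-methyloxiran-2-yl]methoxy}-8-hydroxy-2H-chromen-2-one F3 by direct displacement at C1'. Methylation of F3 (MeI, K2CO3, acetone) comes back to the route at 14.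

Step 2. The lipase may discriminate the enantiomers weakly, since vinyl and propargyl differ little in size, or may prefer the other enantiomer. The fallback sets out from racemate 4 and uses a Sharpless kinetic resolution (Ti(OiPr)4, L-(+)-diisopropyl tartrate, t-BuOOH (0.6 equiv), 4 Å molecular sieves, CH2Cl2, −20 °C), in which recognition rests on the carbinol configuration relative to the alkene face and not on substituent size. The (S)-enantiomer should be epoxidised faster to the erythro epoxy alcohol (1S)-1-[(2R)-oxiran-2-yl]but-3-yn-1-ol F4, and the unreacted (R)-alcohol is recovered, which comes back to the route at 5.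

Step 6. Alkylation may occur at O8 as well, or at both phenols, giving a mixture that is hard to separate. The fallback sets out from bromide 10 and fixes the oxygen pattern before the coupling. Pechmann-type condensation of commercial 2-methoxybenzene-1,3-diol with ethyl propiolate (ZnCl2, 100 °C) should give 7-hydroxy-8-methoxy-2H-chromen-2-one F5 as the only regioisomer, because the two ring positions open to attack are equivalent by symmetry. Williamson etherification of F5 with 10 (K2CO3, acetone, 50 °C) bypasses 12 and comes back to the route at 13.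

**Further compounds**

F1 | step 8 | [(2R,3R)-3-{(2R)-2-[(tert-butyldimethylsilyl)oxy]but-3-en-1-yl}-3-methyloxiran-2-yl]methanol | OC[C@H]1O[C@]1(C)C[C@@H](O[Si](C)(C)C(C)(C)C)C=C
F2 | step 8 | [(2R,3R)-3-{(2R)-2-[(tert-butyldimethylsilyl)oxy]but-3-en-1-yl}-3-methyloxiran-2-yl]methyl 4-methylbenzenesulfonate | Cc1ccc(cc1)S(=O)(=O)OC[C@H]1O[C@]1(C)C[C@@H](O[Si](C)(C)C(C)(C)C)C=C
F3 | step 8 | 7-{[(2R,3R)-3-{(2R)-2-[(tert-butyldimethylsilyl)oxy]but-3-en-1-yl}-3-methyloxiran-2-yl]methoxy}-8-hydroxy-2H-chromen-2-one | Oc1c(OC[C@H]2O[C@]2(C)C[C@@H](O[Si](C)(C)C(C)(C)C)C=C)ccc2ccc(=O)oc12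
F4 | step 2 | (1S)-1-[(2R)-oxiran-2-yl]but-3-yn-1-ol | C#CC[C@H](O)[C@H]1CO1
F5 | step 6 | 7-hydroxy-8-methoxy-2H-chromen-2-one | COc1c(O)ccc2ccc(=O)oc12
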